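**Retrosynthetic overview**

1. The strategy rests on the C4 carbonyl of ring C. It sits between C4a of the symmetrical 1,3,5-trioxygenated ring A and the benzylic carbon C3, while the C3–C1' bond is crowded by the C2' prenyl group of ring B. The C3–C1' bond is therefore carried in as a ready-made benzyl–arene bond and C4 is supplied as carbon monoxide.
2. Pyranone ring C is closed last (O1–C2 and C2–C3), by a one-carbon enaminone extension of deoxybenzoin 17 followed by acid removal of the MOM groups.
3. Key disconnection: C4a–C4 and C4–C3 of 17, giving aryl iodide 15, carbon monoxide 16 and benzylzinc chloride 12.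
4. 12 comes from 3,4-dihydroxybenzaldehyde: the dimethylpyran ring of the chromene is formed first (propargyl Claisen/electrocyclisation at the 4-oxygen), then the prenyl group is set at C7 by Claisen rearrangement of a 1,1-dimethylallyl ether on the 8-oxygen. 15 comes from phloroglucinol.
5. Ring order: rings A and B are bought as arenes, the chromene pyran ring is closed in step 2 and ring C in step 14.

Key step: step 12

Remark on the chemistry: both C5 units are introduced from commercial 3-chloro-3-methylbut-1-yne. Enaminone 18 is drawn as the E isomer, but either geometry would close to the same pyranone.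

**Route**

Step 1
Reactants: 1 3,4-dihydroxybenzaldehyde; 2 3-chloro-3-methylbut-1-yne
Product: 3 3-hydroxy-4-[(2-methylbut-3-yn-2-yl)oxy]benzaldehyde
Conditions: 2 (1.1 equiv), DBU (1.1 equiv), CuCl2·2H2O (1 mol%), MeCN, −5 to 0 °C, Ar
Reagents that add atoms: none
Why: The 4-OH, para to the formyl group, is the more acidic phenol, so one equivalent of DBU should give the 4-phenoxide, which is alkylated in a copper-catalysed O-propargylation of the tertiary propargylic chloride while the 3-OH stays free.

Step 2
Reactants: 3 3-hydroxy-4-[(2-methylbut-3-yn-2-yl)oxy]benzaldehyde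
Product: 5 8-hydroxy-2,2-dimethyl-2H-chromene-6-carbaldehyde, via allenyl catechol 4 (not isolated)
Conditions: PhNEt2, 190 °C, Ar
Reagents that add atoms: none
Why: The aromatic propargyl Claisen rearrangement can deliver productively only to C5 (C3 carries the OH), and the ortho-allenyl phenol should close to the 2,2-dimethyl-2H-chromene by 1,5-hydrogen shift and 6π oxa-electrocyclisation.

Step 3
Reactants: 5 8-hydroxy-2,2-dimethyl-2H-chromene-6-carbaldehyde; 2 3-chloro-3-methylbut-1-yne
Product: 6 2,2-dimethyl-8-[(2-methylbut-3-yn-2-yl)oxy]-2H-chromene-6-carbaldehyde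
Conditions: 2 (1.5 equiv), DBU (1.6 equiv), CuCl2·2H2O (1 mol%), MeCN, 0 °C
Reagents that add atoms: none
Why: The same copper-catalysed O-propargylation is applied to the only remaining phenol, at a temperature far below that needed for rearrangement of the new ether.

Step 4
Reactants: 6 2,2-dimethyl-8-[(2-methylbut-3-yn-2-yl)oxy]-2H-chromene-6-carbaldehyde
Product: 7 2,2-dimethyl-8-[(2-methylbut-3-en-2-yl)oxy]-2H-chromene-6-carbaldehyde
Conditions: H2 (1 atm), Pd/CaCO3 poisoned with Pb(OAc)2 (Lindlar catalyst), quinoline, EtOAc, rt, stopped after 1 equiv H2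
Reagents that add atoms: none
Why: Lindlar semi-hydrogenation should reduce the terminal alkyne much faster than the hindered disubstituted chromene alkene or the aldehyde, giving the 1,1-dimethylallyl ether.

Step 5
Reactants: 7 2,2-dimethyl-8-[(2-methylbut-3-en-2-yl)oxy]-2H-chromene-6-carbaldehyde
Product: 8 8-hydroxy-2,2-dimethyl-7-(3-methylbut-2-enyl)-2H-chromene-6-carbaldehyde
Conditions: PhNEt2, 150 °C, Ar
Reagents that add atoms: none
Why: In the aromatic Claisen rearrangement of the tertiary allyl ether the terminal CH2 should bond to C7, the only free ortho carbon (C8a is blocked by the pyran oxygen), and allyl inversion then gives the linear prenyl group after tautomerisation.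

Step 6
Reactants: 8 8-hydroxy-2,2-dimethyl-7-(3-methylbut-2-enyl)-2H-chromene-6-carbaldehyde
Product: 9 8-(methoxymethoxy)-2,2-dimethyl-7-(3-methylbut-2-enyl)-2H-chromene-6-carbaldehyde
Conditions: NaH, MOMCl, DMF, 0 °C → rt
Reagents that add atoms: chloromethyl methyl ether, COCCl
Why: O-alkylation of the sodium phenoxide with the small, hard MOM chloride should proceed despite the two flanking substituents and masks the acidic OH before the organozinc is made.

Step 7
Reactants: 9 8-(methoxymethoxy)-2,2-dimethyl-7-(3-methylbut-2-enyl)-2H-chromene-6-carbaldehyde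
Product: 10 [8-(methoxymethoxy)-2,2-dimethyl-7-(3-methylbut-2-enyl)-2H-chromen-6-yl]methanol
Conditions: NaBH4, MeOH/THF, 0 °C
Reagents that add atoms: none
Why: Borohydride reduction of the aryl aldehyde is chemoselective and leaves the alkenes and the MOM acetal untouched.

Step 8
Reactants: 10 [8-(methoxymethoxy)-2,2-dimethyl-7-(3-methylbut-2-enyl)-2H-chromen-6-yl]methanol
Product: 11 6-(chloromethyl)-8-(methoxymethoxy)-2,2-dimethyl-7-(3-methylbut-2-enyl)-2H-chromene
Conditions: PPh3, NCS (premixed), THF, 0 °C → rt; filtered quickly and used at once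
Reagents that add atoms: N-chlorosuccinimide, O=C1CCC(=O)N1Cl
Why: In this Appel-type chlorination chloride displaces the alkoxyphosphonium group at the primary benzylic carbon under neutral conditions, so the MOM acetal and the alkenes are not exposed to acid.

Step 9
Reactants: 11 6-(chloromethyl)-8-(methoxymethoxy)-2,2-dimethyl-7-(3-methylbut-2-enyl)-2H-chromene
Product: 12 {[8-(methoxymethoxy)-2,2-dimethyl-7-(3-methylbut-2-enyl)-2H-chromen-6-yl]methyl}zinc chloride (kept as a titrated THF solution of its LiCl complex)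
Conditions: Zn dust (activated with BrCH2CH2Br and TMSCl), LiCl, THF, 0 → 25 °C
Reagents that add atoms: zinc, [Zn]
Why: LiCl-promoted direct insertion of zinc into a benzylic C–Cl bond is standard for alkoxy-substituted benzyl chlorides and tolerates acetals and alkenes, with low temperature limiting Wurtz homocoupling.

Step 10
Reactants: 13 phloroglucinol
Product: 14 1,3,5-tris(methoxymethoxy)benzene
Conditions: NaH (3.6 equiv), MOMCl (3.6 equiv), DMF, 0 °C → rt
Reagents that add atoms: chloromethyl methyl ether, COCCl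
Why: The hard electrophile MOM chloride should alkylate the phenoxide oxygens rather than the ring carbons, giving the tris-acetal.

Step 11
Reactants: 14 1,3,5-tris(methoxymethoxy)benzene
Product: 15 2-iodo-1,3,5-tris(methoxymethoxy)benzene
Conditions: NIS (1.0 equiv), DMF, 0 °C → rt, dark
Reagents that add atoms: N-iodosuccinimide, O=C1CCC(=O)N1I
Why: Electrophilic aromatic iodination of the strongly activated ring needs no acid, the three free positions are equivalent so only one mono-iodide can form, and one equivalent of NIS restrains a second iodination.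

Step 12
Reactants: 15 2-iodo-1,3,5-tris(methoxymethoxy)benzene; 16 carbon monoxide; 12 {[8-(methoxymethoxy)-2,2-dimethyl-7-(3-methylbut-2-enyl)-2H-chromen-6-yl]methyl}zinc chloride
Product: 17 2-[8-(methoxymethoxy)-2,2-dimethyl-7-(3-methylbut-2-enyl)-2H-chromen-6-yl]-1-[2,4,6-tris(methoxymethoxy)phenyl]ethanone
Conditions: Pd(PPh3)4 (5 mol%), CO (1 atm), THF, 50 °C, slow addition of 12 (1.5 equiv)
Reagents that add atoms: none
Why: Oxidative addition of the C–I bond of 15 to zerovalent palladium gives an arylpalladium iodide (divalent palladium), CO inserts to the aroyl complex, benzylzinc chloride 12 transmetalates, and reductive elimination releases ketone 17 and returns zerovalent palladium. The closest known reaction type is the palladium-catalysed carbonylative Negishi coupling of aryl iodides with benzyl- and alkylzinc halides to unsymmetrical ketones. No ring is closed and no stereocentre is formed; the two skeletal bonds made are C4a–C4 and C4–C3 (isoflavone numbering). The selectivity needed is ketone over the diarylmethane from direct coupling: the two ortho MOM-oxy groups retard transmetalation at the crowded arylpalladium but not insertion of the small CO ligand, and a CO-saturated solution with slow addition of 12 reinforces this. Ring A is symmetrical, so 15 is a single isomer, and the neutral conditions should leave the prenyl group, the chromene alkene and all four MOM acetals untouched.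

Step 13
Reactants: 17 2-[8-(methoxymethoxy)-2,2-dimethyl-7-(3-methylbut-2-enyl)-2H-chromen-6-yl]-1-[2,4,6-tris(methoxymethoxy)phenyl]ethanone
Product: 18 (E)-3-(dimethylamino)-2-[8-(methoxymethoxy)-2,2-dimethyl-7-(3-methylbut-2-enyl)-2H-chromen-6-yl]-1-[2,4,6-tris(methoxymethoxy)phenyl]prop-2-en-1-one
Conditions: Me2NCH(OMe)2, toluene, 100 °C
Reagents that add atoms: N,N-dimethylformamide dimethyl acetal, COC(OC)N(C)C
Why: Condensation of the doubly activated methylene (between the carbonyl and ring B) with the amide acetal adds the future C2 as an enaminone under non-acidic conditions that the MOM acetals survive.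

Step 14
Reactants: 18 (E)-3-(dimethylamino)-2-[8-(methoxymethoxy)-2,2-dimethyl-7-(3-methylbut-2-enyl)-2H-chromen-6-yl]-1-[2,4,6-tris(methoxymethoxy)phenyl]prop-2-en-1-one
Product: 20 5,7-dihydroxy-3-[8-hydroxy-2,2-dimethyl-7-(3-methylbut-2-enyl)-2H-chromen-6-yl]-4H-chromen-4-one, via tetrahydroxy enaminone 19 (not isolated)
Conditions: 3 M HCl, MeOH, rt → 45 °C
Reagents that add atoms: none
Why: Acid methanolysis removes the four MOM acetals, and either of the two equivalent ortho hydroxyls of ring A then adds to the enaminone β-carbon and expels dimethylamine (oxa-Michael addition–elimination), closing the pyranone ring while the other ortho hydroxyl becomes the 5-OH.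

**Compound list**

1 | 3,4-dihydroxybenzaldehyde | O=Cc1ccc(O)c(O)c1 | starting material
2 | 3-chloro-3-methylbut-1-yne | C#CC(C)(C)Cl | starting material
3 | 3-hydroxy-4-[(2-methylbut-3-yn-2-yl)oxy]benzaldehyde | O=Cc1ccc(OC(C)(C)C#C)c(O)c1 | intermediate
4 | 3,4-dihydroxy-5-(3-methylbuta-1,2-dienyl)benzaldehyde (allenyl catechol, not isolated) | O=Cc1cc(O)c(O)c(C=C=C(C)C)c1 | intermediate
5 | 8-hydroxy-2,2-dimethyl-2H-chromene-6-carbaldehyde | O=Cc1cc(O)c2OC(C)(C)C=Cc2c1 | intermediate
6 | 2,2-dimethyl-8-[(2-methylbut-3-yn-2-yl)oxy]-2H-chromene-6-carbaldehyde | O=Cc1cc(OC(C)(C)C#C)c2OC(C)(C)C=Cc2c1 | intermediate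
7 | 2,2-dimethyl-8-[(2-methylbut-3-en-2-yl)oxy]-2H-chromene-6-carbaldehyde | O=Cc1cc(OC(C)(C)C=C)c2OC(C)(C)C=Cc2c1 | intermediate
8 | 8-hydroxy-2,2-dimethyl-7-(3-methylbut-2-enyl)-2H-chromene-6-carbaldehyde | O=Cc1cc2C=CC(C)(C)Oc2c(O)c1CC=C(C)C | intermediate
9 | 8-(methoxymethoxy)-2,2-dimethyl-7-(3-methylbut-2-enyl)-2H-chromene-6-carbaldehyde | O=Cc1cc2C=CC(C)(C)Oc2c(OCOC)c1CC=C(C)C | intermediate
10 | [8-(methoxymethoxy)-2,2-dimethyl-7-(3-methylbut-2-enyl)-2H-chromen-6-yl]methanol | OCc1cc2C=CC(C)(C)Oc2c(OCOC)c1CC=C(C)C | intermediate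
11 | 6-(chloromethyl)-8-(methoxymethoxy)-2,2-dimethyl-7-(3-methylbut-2-enyl)-2H-chromene | ClCc1cc2C=CC(C)(C)Oc2c(OCOC)c1CC=C(C)C | intermediate
12 | {[8-(methoxymethoxy)-2,2-dimethyl-7-(3-methylbut-2-enyl)-2H-chromen-6-yl]methyl}zinc chloride | Cl[Zn]Cc1cc2C=CC(C)(C)Oc2c(OCOC)c1CC=C(C)C | intermediate
13 | phloroglucinol (benzene-1,3,5-triol) | Oc1cc(O)cc(O)c1 | starting material
14 | 1,3,5-tris(methoxymethoxy)benzene | COCOc1cc(OCOC)cc(OCOC)c1 | intermediate
15 | 2-iodo-1,3,5-tris(methoxymethoxy)benzene | COCOc1cc(OCOC)c(I)c(OCOC)c1 | intermediate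
16 | carbon monoxide | [C-]#[O+] | starting material
17 | 2-[8-(methoxymethoxy)-2,2-dimethyl-7-(3-methylbut-2-enyl)-2H-chromen-6-yl]-1-[2,4,6-tris(methoxymethoxy)phenyl]ethanone | COCOc1cc(OCOC)c(C(=O)Cc2cc3C=CC(C)(C)Oc3c(OCOC)c2CC=C(C)C)c(OCOC)c1 | intermediate
18 | (E)-3-(dimethylamino)-2-[8-(methoxymethoxy)-2,2-dimethyl-7-(3-methylbut-2-enyl)-2H-chromen-6-yl]-1-[2,4,6-tris(methoxymethoxy)phenyl]prop-2-en-1-one (NMe2 anti to the carbonyl) | COCOc1cc(OCOC)c(C(=O)/C(=C/N(C)C)c2cc3C=CC(C)(C)Oc3c(OCOC)c2CC=C(C)C)c(OCOC)c1 | intermediate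
19 | (E)-3-(dimethylamino)-2-[8-hydroxy-2,2-dimethyl-7-(3-methylbut-2-enyl)-2H-chromen-6-yl]-1-(2,4,6-trihydroxyphenyl)prop-2-en-1-one (tetrahydroxy enaminone, not isolated) | Oc1cc(O)c(C(=O)/C(=C/N(C)C)c2cc3C=CC(C)(C)Oc3c(O)c2CC=C(C)C)c(O)c1 | intermediate
20 | 5,7-dihydroxy-3-[8-hydroxy-2,2-dimethyl-7-(3-methylbut-2-enyl)-2H-chromen-6-yl]-4H-chromen-4-one (no stereocentre) | CC(C)=CCc1c(-c2coc3cc(O)cc(O)c3c2=O)cc2c(c1O)OC(C)(C)C=C2 | target

**Step count**

Total: 14 steps. Longest linear sequence: 12 steps (steps 1–9, then 12–14, from 3,4-dihydroxybenzaldehyde). The ring-A arm is 2 steps (10 and 11) and joins at step 12.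

**Steps most likely to fail**

Step 12. Direct, non-carbonylative coupling, protodeiodination or homocoupling of the benzylzinc may outrun CO insertion at the crowded, electron-rich arylpalladium. The fallback sets out from 14 and 12 and rejoins the route at 17. n-BuLi (THF, 0 °C) would lithiate 14 between two MOM-oxy groups to [2,4,6-tris(methoxymethoxy)phenyl]lithium F1, and DMF would formylate it to 2,4,6-tris(methoxymethoxy)benzaldehyde F2. 1,2-Addition of benzylzinc chloride 12 (THF, MgCl2, 25 °C) would then give racemic 2-[8-(methoxymethoxy)-2,2-dimethyl-7-(3-methylbut-2-enyl)-2H-chromen-6-yl]-1-[2,4,6-tris(methoxymethoxy)phenyl]ethanol F3. Dess–Martin periodinane (NaHCO3, CH2Cl2) would oxidise F3 to 17.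

Step 5. The tertiary allyl group may be lost as isoprene, or may move on by a Cope shift to the para carbon C5, instead of being delivered cleanly to the crowded C7. The fallback sets out from 5 and rejoins the route at 9. Allyl bromide and K2CO3 in acetone would give 2,2-dimethyl-8-(prop-2-enyloxy)-2H-chromene-6-carbaldehyde F4. Its Claisen rearrangement (PhNEt2, 190 °C) cannot eliminate and would place the small allyl group at C7, giving 8-hydroxy-2,2-dimethyl-7-(prop-2-enyl)-2H-chromene-6-carbaldehyde F5. NaH and MOMCl would give 8-(methoxymethoxy)-2,2-dimethyl-7-(prop-2-enyl)-2H-chromene-6-carbaldehyde F6. Cross-metathesis of F6 with 2-methylbut-2-ene (second-generation Grubbs catalyst, CH2Cl2, 40 °C) would turn the allyl into the prenyl group of 9; the hindered chromene alkene should stay out of the metathesis.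

Step 14. In methanolic HCl the freed C8 phenol may add across the neighbouring prenyl alkene (chroman formation), or the alkenes may be hydrated, before all four MOM groups are cleaved. The fallback sets out from 17 and rejoins the route at 20, and separates deprotection from ring closure. ZnBr2 with n-PrSH (CH2Cl2, 0 °C, minutes) would strip the MOM groups from 17 without protic acid, giving 2-[8-hydroxy-2,2-dimethyl-7-(3-methylbut-2-enyl)-2H-chromen-6-yl]-1-(2,4,6-trihydroxyphenyl)ethanone F7. Me2NCH(OMe)2 in THF (rt → 60 °C) would then convert F7 through enaminone 19 directly into 20, because the free ortho hydroxyl closes the ring under these non-acidic conditions.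

**Further compounds**

F1 | step 12 | [2,4,6-tris(methoxymethoxy)phenyl]lithium | [Li]c1c(OCOC)cc(OCOC)cc1OCOC
F2 | step 12 | 2,4,6-tris(methoxymethoxy)benzaldehyde | O=Cc1c(OCOC)cc(OCOC)cc1OCOC
F3 | step 12 | 2-[8-(methoxymethoxy)-2,2-dimethyl-7-(3-methylbut-2-enyl)-2H-chromen-6-yl]-1-[2,4,6-tris(methoxymethoxy)phenyl]ethanol (racemic) | COCOc1cc(OCOC)c(C(O)Cc2cc3C=CC(C)(C)Oc3c(OCOC)c2CC=C(C)C)c(OCOC)c1
F4 | step 5 | 2,2-dimethyl-8-(prop-2-enyloxy)-2H-chromene-6-carbaldehyde | O=Cc1cc(OCC=C)c2OC(C)(C)C=Cc2c1
F5 | step 5 | 8-hydroxy-2,2-dimethyl-7-(prop-2-enyl)-2H-chromene-6-carbaldehyde | O=Cc1cc2C=CC(C)(C)Oc2c(O)c1CC=C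
F6 | step 5 | 8-(methoxymethoxy)-2,2-dimethyl-7-(prop-2-enyl)-2H-chromene-6-carbaldehyde | O=Cc1cc2C=CC(C)(C)Oc2c(OCOC)c1CC=C
F7 | step 14 | 2-[8-hydroxy-2,2-dimethyl-7-(3-methylbut-2-enyl)-2H-chromen-6-yl]-1-(2,4,6-trihydroxyphenyl)ethanone | Oc1cc(O)c(C(=O)Cc2cc3C=CC(C)(C)Oc3c(O)c2CC=C(C)C)c(O)c1
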